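The vessel was a closed, stirred flask at constant volume and temperature, holding substrate and undissolved solid reagent, and earlier runs stood beside it.

| flask | substrate | solid reagent | remark | time |
|---|---|---|---|---|
| Saturday's | 0.010 M | 0.80 equiv | run made earlier |  |
| Monday's | 0.010 M | 1.8 equiv | run made earlier |  |
| Thursday's | 0.020 M | 1.2 equiv | run made earlier |  |
| flask | 0.010 M | 1.20 equiv |  | 10 h |

- Saturday's (time / h: substrate / %, product / %): 0.833: 99.9, 0.4; 1.33: 100.0, 0; 2.00: 98.7, 0.3; 3.00: 97.0, 1.5; 4.00: 94.8, 1.9; 6.00: 91.8, 4.7; 10.0: 77.3, 10.4
- Monday's (time / h: substrate / %, product / %): 0.500: 99.5, 0.9; 1.50: 98.9, 0.9; 3.00: 98.1, 0.8; 4.00: 95.9, 2.0; 6.00: 92.7, 4.5; 8.00: 86.0, 6.8; 10.0: 77.7, 11.0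
- Thursday's (time / h: substrate / %, product / %): 0.833: 100.2, 0; 2.50: 98.2, 0.6; 5.00: 93.7, 2.7; 8.00: 85.8, 6.5; 10.0: 79.6, 11.1

(standard deviation of a reading: 0.5 percentage points)

- percent here means substrate units held: one idle adduct counts as two
- what is said of product includes idle adduct and crystals
- crystals, solid reagent is a solid; its amount is given per volume of the solution
- the analysis behind the earlier runs scatters by 0.5 percentage points, standard deviation
- what may be going on: substrate + product <-> idle adduct; substrate + partner -> product; crystals <-> product; substrate + partner + product -> 2 product; solid reagent <-> partner
- at the start none of the solid reagent is in solution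
- in an amount of product, one idle adduct counts as one product
- the reaction counts as stopped when no species that holds the substrate changes by six tenths of a point or more over the second half of the time
- what has gone from substrate into another species counts as reacted, even if it can come back

- why nothing more happens at 10 h, or that something still does (for what has run out or reacted, a solid counts together with what of it has only dissolved) (the partner has run out first / it is still moving / all of the substrate has reacted)
- share of the substrate used up at 10 h
- product at 10 h, in percent of the substrate charged

I wanted the speed of these runs in one form, so I turned it into a time. Monday's run gave 34.8 h at 10.0 h for what I call the clearing time, the hours the substrate left would need at the run's average speed so far. At 3.00 h the same reading gave 155 h, though that rests on a loss of 1.9 percentage points read with a scatter of 0.5 points. The clearing time read from Monday's run thus shrank by a factor of 4.45, so the average speed of that run was rising.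

Saturday's run gave 34.1 h, despite its very different charge of solid. For the flask, whose charge lies between those two, I took their mean, 34.4 h. That gave me 22.5% used by 10 h. Monday's substrate lost twice its product, so I expected 11.2% product. The clearing time stood well beyond the time asked, and Monday's substrate fell 15 points over its last 4.00 h, so I expected the flask still moving.

The forecast said it is still moving, with 22.4% used (20.8% to 24%) and 10.8% product (9.8% to 11.8%), reasoning that “the amount of solid doesn't matter”.

The answer for the flask was: it is still moving, with 21.5% used and 11.2% product, inside both ranges.

    substrate + product ⇌ idle adduct, settled at all times (K = 1500 L mol⁻¹)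
    substrate + partner → product (k = 2.00 L mol⁻¹ h⁻¹)
    crystals ⇌ product, rate k3*(cs3 - [product]) while solid is left; crystals form when [product] > cs3 (solubility = 7.60 mM, k = 46.0 h⁻¹)
    substrate + partner + product → 2 product (k = 36000 L² mol⁻² h⁻¹)
    solid reagent ⇌ partner, rate k5*(cs5 - [partner]) while solid is left; crystals form when [partner] > cs5 (solubility = 6.20 mM, k = 0.270 h⁻¹)

The clearing time of this flask at 10 h came to 36.6 h. A neighbouring flask, charged with 0.300 equiv of solid reagent and otherwise the same, had used 11.7% of its substrate by that time, below the forecast's low end of 20.8%. The neighbour's clearing time of 75.2 h was twice that of this flask. In the neighbour, undissolved solid reagent stood at 0% of its charge and partner at 0.00239 M, against 46.9% and 0.00526 M in this flask, and its product reached 6.08%.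

The numbers in the tables are simulated with made-up constants; scatter was added.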